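Readings and results were generated by integration for an exercise.

How much product stands at the end of the east, north-east and north-west flasks, and does the charge move it?

the same everywhere: gas 130 mM (held)

| flask | substrate | remark | time |
|---|---|---|---|
| dusk | 0.27 M | run made earlier |  |
| winter | 1.3 M | run made earlier |  |
| east | 0.50 M |  | 8.0 d |
| north-east | 1.0 M |  | 8.0 d |
| north-west | 2.0 M |  | 8.0 d |

| run | time / d | product / % | substrate / % |
|---|---|---|---|
| dusk | 0.417 | 15.0 | 55.0 |
| dusk | 1.25 | 41.8 | 28.9 |
| dusk | 2.50 | 60.8 | 12.5 |
| dusk | 3.00 | 66.0 | 7.7 |
| dusk | 5.00 | 71.4 | 2.4 |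
| dusk | 6.00 | 74.1 | 1.6 |
| dusk | 8.00 | 75.0 | 1.6 |
| winter | 0.417 | 15.2 | 56.3 |
| winter | 1.25 | 43.1 | 28.9 |
| winter | 2.50 | 60.5 | 12.5 |
| winter | 3.00 | 64.7 | 8.2 |
| winter | 5.00 | 72.5 | 1.4 |
| winter | 6.00 | 73.5 | 1.3 |
| winter | 8.00 | 74.2 | 0 |

(scatter of a reading: 1 percentage point)

- at the start none of partner is dissolved
- the analysis behind the earlier runs scatters by 1 percentage point, standard deviation
- candidate steps: substrate <-> intermediate A; substrate -> intermediate B; intermediate A -> product; partner + intermediate B <-> intermediate C; gas <-> partner
- "hardly changes" means that all values lie within two and a half points (for a concentration: within two and a half percent of the largest)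

- amount of product at the end, in percent of the substrate charged for east, north-east, north-west, in this order
- the shape of the row from first to last (rises all the way / falls all the way / falls, then rises / rises, then falls / hardly changes)

The candidate route runs from substrate through intermediate A to product. A side branch leads from substrate to intermediate B, which partner from the gas can turn into intermediate C. So the quantity to carry is the reacted share, or selectivity: product per substrate gone at 8.00 d, pooled over dusk and winter, reads 75.2%.

Winter holds 4.81 times the substrate of dusk, and its substrate stands at ten times the concentration of the gas. Yet product reads 60.8% in dusk and 60.5% in winter at 2.50 d, a gap inside the scatter of 1 percentage point.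

East and north-east lie inside that span, but north-west lies above winter, so its figure rests on the share holding there. Substrate reads 1.6% in dusk and 0% in winter at 8.00 d, so my own reckoning puts product near 75.2% in each new flask.

The forecast gives 75%, 75% and 75%, a row that hardly changes: “So partner and gas can shift the B/C balance but cannot change the product yield.” It fails if a run shows the share leaving 75.2% by more than the scatter of 1 point as the charge rises.

The flasks give 74.0%, 74.0% and 74.0%, so the row hardly changes.

substrate ⇌ intermediate A (K = 0.500, k = 0.00200 min⁻¹); substrate → intermediate B (k = 1.70 × 10⁻⁴ min⁻¹); intermediate A → product (k = 0.00130 min⁻¹); partner + intermediate B ⇌ intermediate C (K = 51.0 L mol⁻¹, k = 2.40 × 10⁻⁴ L mol⁻¹ min⁻¹); gas ⇌ partner, rate k5*(csat - [partner]) (kL = 0.0100 min⁻¹) In east, intermediate B falls from 19.2% at 8.00 d to 3.76% at 80.0 d and intermediate C reaches 22.0%, while product goes from 74.0% to 74.3%. East at 8.00 d holds substrate 0.227% and intermediate A 0.0947%, so the share, taken on what has passed both, gives 75.0%. North-west at 4.00 d still holds substrate 4.11% and intermediate A 1.71%, so the share gives 70.8%, and the flask holds product 69.8%.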